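**Retrosynthetic overview**
- The plan rests on ring A of the apigenin unit: its C5–OH, C7–OH and O1 sit 1,3,5 on a benzene ring whose C6 and C8 are unsubstituted, and it is fused to pyranone ring C through C4a and C8a–O1. That ring is therefore phloroglucinol itself.
- Last disconnection: the two benzyl ethers on the acacetin 5-O and 7-O (BCl3). Key disconnection: C4–C4a and O1–C2 of the apigenin ring C, giving phloroglucinol and the aroylacetate 16 (thermal Mentzer condensation).
- 16 comes from acid 13 (malonate homologation), and 13 from flavone ester 12. The acacetin ring C is closed by Baker–Venkataraman-type acylation and cyclodehydration of hydroxyacetophenone 9 with 4-methoxybenzoyl chloride.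
- 9 comes from the symmetrical phenol 7 (C-acetylation), 7 from aldehyde 5 (Dakin oxidation), and 5 from syringaldehyde and tert-butyl 4-fluorobenzoate (SNAr diaryl ether, then exchange of methyl for benzyl).
- Ring order: acacetin ring C (step 6), then apigenin ring C (step 9); all benzene rings are bought.

Key step: step 9

Remark: the target has no stereocentre. A tert-butyl ester is carried through the SNAr because BBr3 would attack any alkyl ester; the acid set free is re-esterified as the benzyl ester in the benzylation step.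

**Route**

Step 1
Reactants: 1 syringaldehyde (4-hydroxy-3,5-dimethoxybenzaldehyde); 2 tert-butyl 4-fluorobenzoate
Product: 3 tert-butyl 4-(4-formyl-2,6-dimethoxyphenoxy)benzoate
Conditions: Cs2CO3, DMSO, 130 °C, N2
Reagents that add atoms: none
Why: SNAr: the cesium phenoxide of 1 adds para to the ester of 2 and fluoride leaves from the Meisenheimer adduct, while the tert-butyl ester resists acyl attack or dealkylation by phenoxide and the methoxy groups hinder the oxygen less than benzyloxy groups would.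

Step 2
Reactants: 3 tert-butyl 4-(4-formyl-2,6-dimethoxyphenoxy)benzoate
Product: 4 4-(4-formyl-2,6-dihydroxyphenoxy)benzoic acid
Conditions: BBr3 (6 equiv), CH2Cl2, −78 °C to rt; ice-water
Reagents that add atoms: none
Why: Lewis acid dealkylation: BBr3 cleaves both aryl methyl ethers by bromide attack at methyl and the tert-butyl ester by ionisation, whereas the diaryl ether offers no carbon open to substitution and the aldehyde is returned on hydrolysis.

Step 3
Reactants: 4 4-(4-formyl-2,6-dihydroxyphenoxy)benzoic acid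
Product: 5 benzyl 4-[2,6-bis(benzyloxy)-4-formylphenoxy]benzoate
Conditions: BnBr (3.5 equiv), K2CO3, DMF, 60 °C
Reagents that add atoms: benzyl bromide, BrCc1ccccc1
Why: Williamson etherification and carboxylate alkylation: both phenoxides and the carboxylate are benzylated by SN2, which installs ethers that BCl3 can later remove without touching an aryl methyl ether.

Step 4
Reactants: 5 benzyl 4-[2,6-bis(benzyloxy)-4-formylphenoxy]benzoate
Product: 7 benzyl 4-[2,6-bis(benzyloxy)-4-hydroxyphenoxy]benzoate, via aryl formate 6 (not isolated)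
Conditions: mCPBA, CH2Cl2, rt; then Et3N, MeOH, rt
Reagents that add atoms: 3-chloroperoxybenzoic acid (mCPBA), O=C(OO)c1cccc(Cl)c1
Why: Baeyer–Villiger oxidation in its Dakin sense: the aryl group bearing a para-aryloxy donor migrates in the Criegee adduct to give formate 6, which amine-promoted methanolysis cleaves far faster than the benzyl benzoate.

Step 5
Reactants: 7 benzyl 4-[2,6-bis(benzyloxy)-4-hydroxyphenoxy]benzoate
Product: 9 benzyl 4-[3-acetyl-2,6-bis(benzyloxy)-4-hydroxyphenoxy]benzoate, via aryl acetate 8 (not isolated)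
Conditions: Ac2O (1.5 equiv), BF3·OEt2 (3 equiv), AcOH, 0 to 50 °C; aq. NaOAc work-up
Reagents that add atoms: acetic anhydride, CC(=O)OC(C)=O
Why: Friedel–Crafts C-acetylation by way of the O-acetate (Fries rearrangement): the ring carries four oxygen donors, its para position is blocked and its two free ortho positions are equivalent, so a single hydroxyacetophenone should form under mild BF3 activation that spares the benzyl ethers and the deactivated benzoate ring.

Step 6
Reactants: 9 benzyl 4-[3-acetyl-2,6-bis(benzyloxy)-4-hydroxyphenoxy]benzoate; 10 4-methoxybenzoyl chloride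
Product: 12 benzyl 4-[[5,7-bis(benzyloxy)-2-(4-methoxyphenyl)-4-oxo-4H-chromen-6-yl]oxy]benzoate, via 1,3-diketone 11 (not isolated)
Conditions: LiN(SiMe3)2 (3.2 equiv), THF, −78 °C, then 10, −78 °C to rt; aq. NH4Cl; crude, p-TsOH·H2O (cat.), toluene, reflux (Dean–Stark)
Reagents that add atoms: none
Why: Baker–Venkataraman-type Claisen acylation in its lithium polyanion variant followed by acid cyclodehydration: the enolate carbon of the dianion of 9 is acylated by 10, the only free phenol then adds to the anisoyl ketone and water is lost, so the aryloxy group can only end up at C6 of the flavone.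

Step 7
Reactants: 12 benzyl 4-[[5,7-bis(benzyloxy)-2-(4-methoxyphenyl)-4-oxo-4H-chromen-6-yl]oxy]benzoate
Product: 13 4-[[5,7-bis(benzyloxy)-2-(4-methoxyphenyl)-4-oxo-4H-chromen-6-yl]oxy]benzoic acid
Conditions: LiOH·H2O (3 equiv), THF/H2O 3:1, rt to 40 °C; then 1 M HCl to pH 3
Reagents that add atoms: lithium hydroxide, [Li+].[OH-]
Why: Saponification (BAc2): hydroxide cleaves the benzyl ester under conditions mild enough that the 2-aryl-4-pyranone ring and the ethers should remain intact.

Step 8
Reactants: 13 4-[[5,7-bis(benzyloxy)-2-(4-methoxyphenyl)-4-oxo-4H-chromen-6-yl]oxy]benzoic acid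
Product: 16 ethyl 3-[4-[[5,7-bis(benzyloxy)-2-(4-methoxyphenyl)-4-oxo-4H-chromen-6-yl]oxy]phenyl]-3-oxopropanoate, via acyl imidazole 14 (not isolated), via aroylmalonic half ester 15 (not isolated)
Conditions: CDI, THF, rt; then KO2CCH2CO2Et, MgCl2, Et3N, MeCN/THF, rt to 45 °C; 1 M HCl
Reagents that add atoms: potassium ethyl malonate, CCOC(=O)CC(=O)[O-].[K+]
Why: Masamune–Brooks homologation: the acyl imidazole acylates the magnesium enolate of ethyl malonate at carbon and the malonic half ester decarboxylates on acidification, a near-neutral sequence that leaves the flavone untouched.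

Step 9
Reactants: 16 ethyl 3-[4-[[5,7-bis(benzyloxy)-2-(4-methoxyphenyl)-4-oxo-4H-chromen-6-yl]oxy]phenyl]-3-oxopropanoate; 17 phloroglucinol (4 equiv)
Product: 20 5,7-bis(benzyloxy)-6-[4-(5,7-dihydroxy-4-oxo-4H-chromen-2-yl)phenoxy]-2-(4-methoxyphenyl)-4H-chromen-4-one (5,7-di-O-benzylcryptomerin A), via aroylketene 18 (not isolated), via aryl 1,3-diketone 19 (not isolated)
Conditions: neat melt, microwave, 240 °C, about 10 min, N2 stream
Reagents that add atoms: none
Why: Thermal condensation of a phenol with a beta-keto ester (Mentzer pyrone synthesis, the acid-free counterpart of the Simonis chromone synthesis): at 240 °C 16 should lose ethanol to the aroylketene 18, which C-acylates molten phloroglucinol to the ortho-hydroxyaryl 1,3-diketone 19 and so forms C4–C4a. Ring C of the apigenin unit is then closed at oxygen: the neighbouring phenol adds to the aryl ketone (6-exo-trig) and water is lost, forming O1–C2 and the pyranone. No stereocentre is formed. The step needs chromone over 4-arylcoumarin selectivity, which the absence of acid should secure because the ester carbon and not the ketone is then the acylating centre; regiochemistry does not arise because the three ring carbons and three hydroxyls of phloroglucinol are equivalent, so the apigenin hydroxyls need no protection. The acacetin ring A is fully etherified, bears the deactivating C4 carbonyl and has only C8 free, so it should not compete with the fourfold excess of phloroglucinol, and the new flavone is deactivated towards a second acylation.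

Step 10
Reactants: 20 5,7-di-O-benzylcryptomerin A
Product: 21 cryptomerin A, 6-[4-(5,7-dihydroxy-4-oxo-4H-chromen-2-yl)phenoxy]-5,7-dihydroxy-2-(4-methoxyphenyl)-4H-chromen-4-one
Conditions: BCl3 (8 equiv), pentamethylbenzene (6 equiv), CH2Cl2, −78 to 0 °C; H2O
Reagents that add atoms: none
Why: Lewis acid debenzylation: BCl3 ionises the benzyl ethers (the 5-O-benzyl helped by chelation to the C4 carbonyl), pentamethylbenzene traps the benzyl cation by Friedel–Crafts alkylation so the phloroglucinol ring is not C-benzylated, and the unchelated 4'-methyl ether should survive at or below 0 °C.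

**Compound list**

1 | syringaldehyde (4-hydroxy-3,5-dimethoxybenzaldehyde) | COc1cc(C=O)cc(OC)c1O | starting material
2 | tert-butyl 4-fluorobenzoate | CC(C)(C)OC(=O)c1ccc(F)cc1 | starting material
3 | tert-butyl 4-(4-formyl-2,6-dimethoxyphenoxy)benzoate | CC(C)(C)OC(=O)c1ccc(Oc2c(OC)cc(C=O)cc2OC)cc1 | intermediate
4 | 4-(4-formyl-2,6-dihydroxyphenoxy)benzoic acid | OC(=O)c1ccc(Oc2c(O)cc(C=O)cc2O)cc1 | intermediate
5 | benzyl 4-[2,6-bis(benzyloxy)-4-formylphenoxy]benzoate | O=Cc1cc(OCc2ccccc2)c(Oc2ccc(C(=O)OCc3ccccc3)cc2)c(OCc2ccccc2)c1 | intermediate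
6 | benzyl 4-[2,6-bis(benzyloxy)-4-(formyloxy)phenoxy]benzoate (aryl formate, not isolated) | O=COc1cc(OCc2ccccc2)c(Oc2ccc(C(=O)OCc3ccccc3)cc2)c(OCc2ccccc2)c1 | intermediate
7 | benzyl 4-[2,6-bis(benzyloxy)-4-hydroxyphenoxy]benzoate | Oc1cc(OCc2ccccc2)c(Oc2ccc(C(=O)OCc3ccccc3)cc2)c(OCc2ccccc2)c1 | intermediate
8 | benzyl 4-[4-(acetyloxy)-2,6-bis(benzyloxy)phenoxy]benzoate (aryl acetate, not isolated) | CC(=O)Oc1cc(OCc2ccccc2)c(Oc2ccc(C(=O)OCc3ccccc3)cc2)c(OCc2ccccc2)c1 | intermediate
9 | benzyl 4-[3-acetyl-2,6-bis(benzyloxy)-4-hydroxyphenoxy]benzoate | CC(=O)c1c(O)cc(OCc2ccccc2)c(Oc2ccc(C(=O)OCc3ccccc3)cc2)c1OCc1ccccc1 | intermediate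
10 | 4-methoxybenzoyl chloride | COc1ccc(C(=O)Cl)cc1 | starting material
11 | benzyl 4-[2,6-bis(benzyloxy)-4-hydroxy-3-[3-(4-methoxyphenyl)-3-oxopropanoyl]phenoxy]benzoate (1,3-diketone, not isolated) | COc1ccc(C(=O)CC(=O)c2c(O)cc(OCc3ccccc3)c(Oc3ccc(C(=O)OCc4ccccc4)cc3)c2OCc2ccccc2)cc1 | intermediate
12 | benzyl 4-[[5,7-bis(benzyloxy)-2-(4-methoxyphenyl)-4-oxo-4H-chromen-6-yl]oxy]benzoate | COc1ccc(-c2cc(=O)c3c(OCc4ccccc4)c(Oc4ccc(C(=O)OCc5ccccc5)cc4)c(OCc4ccccc4)cc3o2)cc1 | intermediate
13 | 4-[[5,7-bis(benzyloxy)-2-(4-methoxyphenyl)-4-oxo-4H-chromen-6-yl]oxy]benzoic acid | COc1ccc(-c2cc(=O)c3c(OCc4ccccc4)c(Oc4ccc(C(=O)O)cc4)c(OCc4ccccc4)cc3o2)cc1 | intermediate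
14 | 5,7-bis(benzyloxy)-6-[4-(imidazole-1-carbonyl)phenoxy]-2-(4-methoxyphenyl)-4H-chromen-4-one (acyl imidazole, not isolated) | COc1ccc(-c2cc(=O)c3c(OCc4ccccc4)c(Oc4ccc(C(=O)n5ccnc5)cc4)c(OCc4ccccc4)cc3o2)cc1 | intermediate
15 | 2-[4-[[5,7-bis(benzyloxy)-2-(4-methoxyphenyl)-4-oxo-4H-chromen-6-yl]oxy]benzoyl]-3-ethoxy-3-oxopropanoic acid (aroylmalonic half ester, not isolated) | CCOC(=O)C(C(=O)O)C(=O)c1ccc(Oc2c(OCc3ccccc3)cc3oc(-c4ccc(OC)cc4)cc(=O)c3c2OCc2ccccc2)cc1 | intermediate
16 | ethyl 3-[4-[[5,7-bis(benzyloxy)-2-(4-methoxyphenyl)-4-oxo-4H-chromen-6-yl]oxy]phenyl]-3-oxopropanoate | CCOC(=O)CC(=O)c1ccc(Oc2c(OCc3ccccc3)cc3oc(-c4ccc(OC)cc4)cc(=O)c3c2OCc2ccccc2)cc1 | intermediate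
17 | phloroglucinol (benzene-1,3,5-triol) | Oc1cc(O)cc(O)c1 | starting material
18 | 5,7-bis(benzyloxy)-2-(4-methoxyphenyl)-6-[4-(3-oxoprop-2-enoyl)phenoxy]-4H-chromen-4-one (aroylketene, not isolated) | O=C=CC(=O)c1ccc(Oc2c(OCc3ccccc3)cc3oc(-c4ccc(OC)cc4)cc(=O)c3c2OCc2ccccc2)cc1 | intermediate
19 | 1-[4-[[5,7-bis(benzyloxy)-2-(4-methoxyphenyl)-4-oxo-4H-chromen-6-yl]oxy]phenyl]-3-(2,4,6-trihydroxyphenyl)propane-1,3-dione (aryl 1,3-diketone, not isolated) | O=C(CC(=O)c1c(O)cc(O)cc1O)c1ccc(Oc2c(OCc3ccccc3)cc3oc(-c4ccc(OC)cc4)cc(=O)c3c2OCc2ccccc2)cc1 | intermediate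
20 | 5,7-bis(benzyloxy)-6-[4-(5,7-dihydroxy-4-oxo-4H-chromen-2-yl)phenoxy]-2-(4-methoxyphenyl)-4H-chromen-4-one (5,7-di-O-benzylcryptomerin A) | COc1ccc(-c2cc(=O)c3c(OCc4ccccc4)c(Oc4ccc(-c5cc(=O)c6c(O)cc(O)cc6o5)cc4)c(OCc4ccccc4)cc3o2)cc1 | intermediate
21 | cryptomerin A | COc1ccc(-c2cc(=O)c3c(O)c(Oc4ccc(-c5cc(=O)c6c(O)cc(O)cc6o5)cc4)c(O)cc3o2)cc1 | target

**Step count**
Total: 10 steps. Longest linear sequence: 10 steps (1 to 21; compounds 2, 10 and 17 enter as bought fragments).

**Steps most likely to fail**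

1. Step 9 (key step). In the phenolic melt at 240 °C the benzyl groups of the acacetin unit may migrate to phloroglucinol. The water released may also cleave 16 to the methyl ketone before acylation, or ring closure may take the coumarin course.
Fallback: the apigenin pyranone would be built stepwise on a preformed phloroacetophenone. The fallback sets out from acid 13. Oxalyl chloride with catalytic DMF in CH2Cl2 should give 4-[[5,7-bis(benzyloxy)-2-(4-methoxyphenyl)-4-oxo-4H-chromen-6-yl]oxy]benzoyl chloride F1. This would acylate the lithium dianion (LiN(SiMe3)2, THF, −78 °C) of commercial 1-[2,4-bis(benzyloxy)-6-hydroxyphenyl]ethanone (CC(=O)c1c(O)cc(OCc2ccccc2)cc1OCc1ccccc1) to give 1-[2,4-bis(benzyloxy)-6-hydroxyphenyl]-3-[4-[[5,7-bis(benzyloxy)-2-(4-methoxyphenyl)-4-oxo-4H-chromen-6-yl]oxy]phenyl]propane-1,3-dione F2. Catalytic p-TsOH in refluxing toluene should close this to tetra-O-benzylcryptomerin A F3. BCl3 with pentamethylbenzene (CH2Cl2, −78 to 0 °C) would then remove all four benzyl groups, and the fallback comes back to the route at the target 21.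

2. Step 5. BF3 may strip the benzyl ether next to the new ketone by chelation-assisted cleavage, or move a benzyl group onto carbon, before the Fries step is complete.
Fallback: the acetyl group would be introduced without a strong Lewis acid. The fallback sets out from phenol 7. Ortho-formylation with MgCl2, Et3N and paraformaldehyde in refluxing MeCN (Casnati–Skattebøl conditions; both ortho positions are equivalent) should give benzyl 4-[2,6-bis(benzyloxy)-3-formyl-4-hydroxyphenoxy]benzoate F4. MeMgBr (2.2 equiv, THF, −78 °C) should add to the chelated aldehyde in preference to the benzyl ester and give racemic benzyl 4-[2,6-bis(benzyloxy)-4-hydroxy-3-(1-hydroxyethyl)phenoxy]benzoate F5. MnO2 in CH2Cl2 would oxidise the benzylic alcohol, and the fallback comes back to the route at 9.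

3. Step 1. The phenoxide of 1 is flanked by two methoxy groups and conjugated to the aldehyde, and the fluoroarene is only weakly activated, so the addition may stall and the aldehyde may degrade on long heating.
Fallback: the ether would be made by oxidative copper coupling (Chan–Lam–Evans) instead of SNAr. The fallback sets out from 1: with [4-(tert-butoxycarbonyl)phenyl]boronic acid (CC(C)(C)OC(=O)c1ccc(B(O)O)cc1), Cu(OAc)2, pyridine and 4 Å molecular sieves in CH2Cl2 under air at rt it should give 3 directly, where it comes back to the route. No new compound is made.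

Further compounds
F1 | step 9 | 4-[[5,7-bis(benzyloxy)-2-(4-methoxyphenyl)-4-oxo-4H-chromen-6-yl]oxy]benzoyl chloride | COc1ccc(-c2cc(=O)c3c(OCc4ccccc4)c(Oc4ccc(C(Cl)=O)cc4)c(OCc4ccccc4)cc3o2)cc1
F2 | step 9 | 1-[2,4-bis(benzyloxy)-6-hydroxyphenyl]-3-[4-[[5,7-bis(benzyloxy)-2-(4-methoxyphenyl)-4-oxo-4H-chromen-6-yl]oxy]phenyl]propane-1,3-dione | COc1ccc(-c2cc(=O)c3c(OCc4ccccc4)c(Oc4ccc(C(=O)CC(=O)c5c(O)cc(OCc6ccccc6)cc5OCc5ccccc5)cc4)c(OCc4ccccc4)cc3o2)cc1
F3 | step 9 | 5,7-bis(benzyloxy)-6-[4-[5,7-bis(benzyloxy)-4-oxo-4H-chromen-2-yl]phenoxy]-2-(4-methoxyphenyl)-4H-chromen-4-one (tetra-O-benzylcryptomerin A) | COc1ccc(-c2cc(=O)c3c(OCc4ccccc4)c(Oc4ccc(-c5cc(=O)c6c(OCc7ccccc7)cc(OCc7ccccc7)cc6o5)cc4)c(OCc4ccccc4)cc3o2)cc1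
F4 | step 5 | benzyl 4-[2,6-bis(benzyloxy)-3-formyl-4-hydroxyphenoxy]benzoate | O=Cc1c(O)cc(OCc2ccccc2)c(Oc2ccc(C(=O)OCc3ccccc3)cc2)c1OCc1ccccc1
F5 | step 5 | benzyl 4-[2,6-bis(benzyloxy)-4-hydroxy-3-(1-hydroxyethyl)phenoxy]benzoate (racemic) | CC(O)c1c(O)cc(OCc2ccccc2)c(Oc2ccc(C(=O)OCc3ccccc3)cc2)c1OCc1ccccc1
F0 | step 1 | none | none
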